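The disconnection on which everything rests is the aryl ether bond O1–C8a of ring C. The C4 carbonyl lies ortho to C8a on ring A, and the C2 carbinol oxygen can reach C8a through a six-membered transition state, so a C2 alkoxide can displace fluoride from C8a by addition–elimination. This closes the pyranone ring in one operation without touching the C2–O bond, so the (2S) centre, set beforehand by copper-catalysed Si-face β-borylation/oxidation of a chalcone, is carried through. The precursor is an open-chain (S)-β-hydroxy ketone whose ring A bears fluorine at the future C8a, flanked by the acyl group and the side chain (Evans alkylation, Negishi coupling).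

Key step: step 13

Remark: flavanone numbering is used (O1, C2, C3, C4, C4a, C5–C8, C8a; ring A = benzo ring, ring B = 2-aryl ring, ring C = pyranone). 5-Fluororesorcinol and (R)-4-methyldihydrofuran-2(3H)-one are assumed to be purchasable.

Step 1
Reactants: 1 5-fluorobenzene-1,3-diol
Product: 2 1-fluoro-3,5-bis(methoxymethoxy)benzene
Conditions: NaH (2.4 equiv), MOMCl (2.3 equiv), DMF, 0 °C to rt
Reagents that add atoms: chloromethyl methyl ether, COCCl
Why: Williamson-type O-alkylation of the bis-phenoxide should mask both phenols as base-stable acetals that later fall to mild acid.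

Step 2
Reactants: 2 1-fluoro-3,5-bis(methoxymethoxy)benzene
Product: 3 2-fluoro-1,3-diiodo-4,6-bis(methoxymethoxy)benzene
Conditions: NIS (2.1 equiv), MeCN, 0 °C to rt, dark
Reagents that add atoms: N-iodosuccinimide, O=C1CCC(=O)N1I
Why: Electrophilic aromatic iodination should place each iodine ortho to fluorine and para to an acetal oxygen, the site between the two acetal oxygens being the most hindered, as in the 4,6-dihalogenation of resorcinol diethers.

Step 3
Reactants: 3 2-fluoro-1,3-diiodo-4,6-bis(methoxymethoxy)benzene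
Product: 5 1-[2-fluoro-3-iodo-4,6-bis(methoxymethoxy)phenyl]ethan-1-one, via arylmagnesium chloride 4 (not isolated)
Conditions: iPrMgCl·LiCl (1.0 equiv), THF, −40 °C; then MeC(O)N(OMe)Me, −40 to 0 °C; aq NH4Cl
Reagents that add atoms: N-methoxy-N-methylacetamide, CC(=O)N(C)OC; isopropylmagnesium chloride–lithium chloride, CC(C)[Mg]Cl.[Li+].[Cl-] (magnesium held in 4 only)
Why: Iodine–magnesium exchange should stop after one iodine because the first arylmagnesium deactivates the second, and Weinreb amide acylation stops at the ketone through its chelated tetrahedral adduct.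

Step 4
Reactants: 6 (R)-4-methyldihydrofuran-2(3H)-one
Product: 9 (R)-4-[(tert-butyldimethylsilyl)oxy]-3-methylbutanoic acid, via potassium hydroxy carboxylate 7 (not isolated), via bis-silyl ester ether 8 (not isolated)
Conditions: KOH (1.05 equiv), MeOH/H2O, rt, evaporate; TBSCl (2.2 equiv), imidazole, DMF, rt; then MeOH/H2O, rt
Reagents that add atoms: potassium hydroxide, [K+].[OH-]; tert-butyldimethylsilyl chloride, CC(C)(C)[Si](C)(C)Cl
Why: Saponification opens the lactone, and exhaustive silylation followed by selective hydrolysis of the labile silyl ester should leave the primary silyl ether, with the methyl-bearing stereocenter taken unchanged from the chiral pool.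

Step 5
Reactants: 9 (R)-4-[(tert-butyldimethylsilyl)oxy]-3-methylbutanoic acid
Product: 11 (S)-4-benzyl-3-[(R)-4-[(tert-butyldimethylsilyl)oxy]-3-methylbutanoyl]oxazolidin-2-one, via mixed pivalic anhydride 10 (not isolated)
Conditions: PivCl, Et3N, THF, −20 °C; then LiCl, (S)-4-benzyloxazolidin-2-one, rt
Reagents that add atoms: (S)-4-benzyloxazolidin-2-one, O=C1N[C@@H](Cc2ccccc2)CO1; pivaloyl chloride, CC(C)(C)C(Cl)=O (acyl group held in 10 only)
Why: Mixed-anhydride N-acylation should attach the Evans auxiliary without touching the β-stereocenter.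

Step 6
Reactants: 11 (S)-4-benzyl-3-[(R)-4-[(tert-butyldimethylsilyl)oxy]-3-methylbutanoyl]oxazolidin-2-one
Product: 13 (S)-4-benzyl-3-[(2S,3R)-4-[(tert-butyldimethylsilyl)oxy]-3-methyl-2-(3-methylbut-2-en-1-yl)butanoyl]oxazolidin-2-one, via sodium Z-enolate 12 (not isolated)
Conditions: NaHMDS (1.1 equiv), THF, −78 °C; prenyl bromide (3 equiv), −78 to −40 °C
Reagents that add atoms: 1-bromo-3-methylbut-2-ene, CC(C)=CCBr; sodium hexamethyldisilazide, C[Si](C)(C)[N-][Si](C)(C)C.[Na+] (sodium held in 12 only)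
Why: Evans asymmetric alkylation: the chelated Z-enolate should be prenylated on the face opposite the benzyl group, which sets the new α-stereocenter as (S) under auxiliary control.

Step 7
Reactants: 13 (S)-4-benzyl-3-[(2S,3R)-4-[(tert-butyldimethylsilyl)oxy]-3-methyl-2-(3-methylbut-2-en-1-yl)butanoyl]oxazolidin-2-one
Product: 14 (2S,3R)-4-[(tert-butyldimethylsilyl)oxy]-3-methyl-2-(3-methylbut-2-en-1-yl)butan-1-ol
Conditions: LiBH4, MeOH (1 equiv), Et2O, 0 °C
Reagents that add atoms: none
Why: Reductive cleavage of the imide with LiBH4 should give the primary alcohol and release the auxiliary without epimerisation.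

Step 8
Reactants: 14 (2S,3R)-4-[(tert-butyldimethylsilyl)oxy]-3-methyl-2-(3-methylbut-2-en-1-yl)butan-1-ol
Product: 15 tert-butyl{[(2R,3S)-3-(iodomethyl)-2,6-dimethylhept-5-en-1-yl]oxy}dimethylsilane
Conditions: I2, PPh3, imidazole, CH2Cl2, 0 °C to rt
Reagents that add atoms: iodine, II
Why: Appel-type iodination should convert the primary alcohol into the iodide at a carbon that is not a stereocenter.

Step 9
Reactants: 15 tert-butyl{[(2R,3S)-3-(iodomethyl)-2,6-dimethylhept-5-en-1-yl]oxy}dimethylsilane and 5 1-[2-fluoro-3-iodo-4,6-bis(methoxymethoxy)phenyl]ethan-1-one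
Product: 17 1-{3-[(2R,3R)-4-[(tert-butyldimethylsilyl)oxy]-3-methyl-2-(3-methylbut-2-en-1-yl)butyl]-2-fluoro-4,6-bis(methoxymethoxy)phenyl}ethan-1-one, via alkylzinc iodide 16 (not isolated)
Conditions: Zn dust (activated with BrCH2CH2Br, TMSCl), LiCl, THF, 40 °C; then 5, Pd(OAc)2 (3 mol%), SPhos (6 mol%), THF, rt to 45 °C
Reagents that add atoms: zinc, [Zn] (held in 16 only)
Why: Zinc insertion followed by Negishi coupling should join the primary alkylzinc to the aryl iodide while tolerating the ketone, the silyl ether and the alkene, and the stereocenters are not at the metal-bearing carbon.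

Step 10
Reactants: 18 4-hydroxy-2-methoxybenzaldehyde
Product: 19 2-methoxy-4-(methoxymethoxy)benzaldehyde
Conditions: NaH (1.2 equiv), MOMCl (1.2 equiv), DMF, 0 °C
Reagents that add atoms: chloromethyl methyl ether, COCCl
Why: O-alkylation of the phenoxide masks the ring B phenol so that no quinone methide can form at the later benzylic ether.

Step 11
Reactants: 17 1-{3-[(2R,3R)-4-[(tert-butyldimethylsilyl)oxy]-3-methyl-2-(3-methylbut-2-en-1-yl)butyl]-2-fluoro-4,6-bis(methoxymethoxy)phenyl}ethan-1-one and 19 2-methoxy-4-(methoxymethoxy)benzaldehyde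
Product: 20 (E)-1-{3-[(2R,3R)-4-[(tert-butyldimethylsilyl)oxy]-3-methyl-2-(3-methylbut-2-en-1-yl)butyl]-2-fluoro-4,6-bis(methoxymethoxy)phenyl}-3-[2-methoxy-4-(methoxymethoxy)phenyl]prop-2-en-1-one
Conditions: KOH, EtOH, rt
Reagents that add atoms: none
Why: Claisen–Schmidt condensation (aldol addition then E1cB dehydration) should give the E-chalcone, the aldehyde having no α-hydrogen.

Step 12
Reactants: 20 (E)-1-{3-[(2R,3R)-4-[(tert-butyldimethylsilyl)oxy]-3-methyl-2-(3-methylbut-2-en-1-yl)butyl]-2-fluoro-4,6-bis(methoxymethoxy)phenyl}-3-[2-methoxy-4-(methoxymethoxy)phenyl]prop-2-en-1-one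
Product: 22 (3S)-1-{3-[(2R,3R)-4-[(tert-butyldimethylsilyl)oxy]-3-methyl-2-(3-methylbut-2-en-1-yl)butyl]-2-fluoro-4,6-bis(methoxymethoxy)phenyl}-3-hydroxy-3-[2-methoxy-4-(methoxymethoxy)phenyl]propan-1-one, via pinacol boronate 21 (not isolated)
Conditions: CuCl (5 mol%), NaOt-Bu (10 mol%), (R)-1-[(S)-2-(diphenylphosphino)ferrocenyl]ethyldicyclohexylphosphine or its antipode (6 mol%), B2pin2 (1.2 equiv), MeOH (2 equiv), THF, rt; then NaBO3·4H2O, THF/H2O, rt
Reagents that add atoms: sodium perborate tetrahydrate, [Na+].[O-]OB=O.O.O.O.O; bis(pinacolato)diboron, CC1(C)OB(OC1(C)C)B1OC(C)(C)C(C)(C)O1 (boron held in 21 only)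
Why: Copper-catalysed asymmetric conjugate borylation should deliver boron to the Si face of C-β under ligand control (the ligand antipode that does so is fixed in a test run), and perborate oxidation replaces boron by hydroxyl with retention to give the (S)-carbinol.

Step 13
Reactants: 22 (3S)-1-{3-[(2R,3R)-4-[(tert-butyldimethylsilyl)oxy]-3-methyl-2-(3-methylbut-2-en-1-yl)butyl]-2-fluoro-4,6-bis(methoxymethoxy)phenyl}-3-hydroxy-3-[2-methoxy-4-(methoxymethoxy)phenyl]propan-1-one
Product: 24 (2S)-8-[(2R,3R)-4-[(tert-butyldimethylsilyl)oxy]-3-methyl-2-(3-methylbut-2-en-1-yl)butyl]-2-[2-methoxy-4-(methoxymethoxy)phenyl]-5,7-bis(methoxymethoxy)chroman-4-one, via potassium alkoxide 23 (not isolated)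
Conditions: KHMDS (1.05 equiv), THF, −78 to 0 °C; pH 7 phosphate buffer
Reagents that add atoms: potassium hexamethyldisilazide, C[Si](C)(C)[N-][Si](C)(C)C.[K+] (potassium held in 23 only)
Why: KHMDS should deprotonate the C2 hydroxyl irreversibly to alkoxide 23, whose oxygen adds to C8a (ipso to fluorine) to give a Meisenheimer anion delocalised into the ortho C4 carbonyl, and loss of fluoride restores aromaticity (addition–elimination). The closest known reaction type is the intramolecular SNAr etherification of 2-fluoroaryl ketones that gives chroman-4-ones. Ring C closes as a six-membered ring in a 6-exo-trig mode at the arene carbon. No stereocenter is formed: C2 keeps the (S) configuration from step 12 because its C–O bond is never broken, in contrast to an oxa-Michael closure. The step needs substitution to outrun retro-aldol cleavage and E1cB dehydration of the aldolate; this is secured by one equivalent of base at low temperature (no base is left once fluoride leaves), by the single fluorine as the only leaving group, and by the silyl ether that keeps the side-chain hydroxyl from a seven-membered closure.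

Step 14
Reactants: 24 (2S)-8-[(2R,3R)-4-[(tert-butyldimethylsilyl)oxy]-3-methyl-2-(3-methylbut-2-en-1-yl)butyl]-2-[2-methoxy-4-(methoxymethoxy)phenyl]-5,7-bis(methoxymethoxy)chroman-4-one
Product: 25 (2S)-5,7-dihydroxy-8-[(2R,3R)-4-hydroxy-3-methyl-2-(3-methylbut-2-en-1-yl)butyl]-2-(4-hydroxy-2-methoxyphenyl)chroman-4-one
Conditions: 3 M aq HCl, MeOH, 45 °C
Reagents that add atoms: none
Why: Acid-catalysed acetal exchange and desilylation in methanol should remove the three MOM groups and the silyl ether in one operation, leaving the methyl ether, the alkene and the three stereocenters untouched.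

Compound list
1 | 5-fluorobenzene-1,3-diol | Oc1cc(O)cc(F)c1 | starting material
2 | 1-fluoro-3,5-bis(methoxymethoxy)benzene | COCOc1cc(F)cc(OCOC)c1 | intermediate
3 | 2-fluoro-1,3-diiodo-4,6-bis(methoxymethoxy)benzene | COCOc1cc(OCOC)c(I)c(F)c1I | intermediate
4 | [2-fluoro-3-iodo-4,6-bis(methoxymethoxy)phenyl]magnesium chloride | COCOc1cc(OCOC)c([Mg]Cl)c(F)c1I | intermediate
5 | 1-[2-fluoro-3-iodo-4,6-bis(methoxymethoxy)phenyl]ethan-1-one | CC(=O)c1c(OCOC)cc(OCOC)c(I)c1F | intermediate
6 | (R)-4-methyldihydrofuran-2(3H)-one | C[C@H]1COC(=O)C1 | starting material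
7 | potassium (R)-4-hydroxy-3-methylbutanoate | C[C@@H](CO)CC(=O)[O-].[K+] | intermediate
8 | tert-butyldimethylsilyl (R)-4-[(tert-butyldimethylsilyl)oxy]-3-methylbutanoate | C[C@@H](CO[Si](C)(C)C(C)(C)C)CC(=O)O[Si](C)(C)C(C)(C)C | intermediate
9 | (R)-4-[(tert-butyldimethylsilyl)oxy]-3-methylbutanoic acid | C[C@@H](CO[Si](C)(C)C(C)(C)C)CC(=O)O | intermediate
10 | (R)-4-[(tert-butyldimethylsilyl)oxy]-3-methylbutanoic pivalic anhydride | C[C@@H](CO[Si](C)(C)C(C)(C)C)CC(=O)OC(=O)C(C)(C)C | intermediate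
11 | (S)-4-benzyl-3-[(R)-4-[(tert-butyldimethylsilyl)oxy]-3-methylbutanoyl]oxazolidin-2-one | C[C@@H](CO[Si](C)(C)C(C)(C)C)CC(=O)N1[C@@H](Cc2ccccc2)COC1=O | intermediate
12 | sodium (Z)-enolate of 11 | C[C@@H](CO[Si](C)(C)C(C)(C)C)/C=C(\[O-])N1[C@@H](Cc2ccccc2)COC1=O.[Na+] | intermediate
13 | (S)-4-benzyl-3-[(2S,3R)-4-[(tert-butyldimethylsilyl)oxy]-3-methyl-2-(3-methylbut-2-en-1-yl)butanoyl]oxazolidin-2-one | C[C@@H](CO[Si](C)(C)C(C)(C)C)[C@H](CC=C(C)C)C(=O)N1[C@@H](Cc2ccccc2)COC1=O | intermediate
14 | (2S,3R)-4-[(tert-butyldimethylsilyl)oxy]-3-methyl-2-(3-methylbut-2-en-1-yl)butan-1-ol | C[C@@H](CO[Si](C)(C)C(C)(C)C)[C@H](CC=C(C)C)CO | intermediate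
15 | tert-butyl{[(2R,3S)-3-(iodomethyl)-2,6-dimethylhept-5-en-1-yl]oxy}dimethylsilane | C[C@@H](CO[Si](C)(C)C(C)(C)C)[C@H](CC=C(C)C)CI | intermediate
16 | {(2S,3R)-4-[(tert-butyldimethylsilyl)oxy]-3-methyl-2-(3-methylbut-2-en-1-yl)butyl}zinc iodide | C[C@@H](CO[Si](C)(C)C(C)(C)C)[C@H](CC=C(C)C)C[Zn]I | intermediate
17 | 1-{3-[(2R,3R)-4-[(tert-butyldimethylsilyl)oxy]-3-methyl-2-(3-methylbut-2-en-1-yl)butyl]-2-fluoro-4,6-bis(methoxymethoxy)phenyl}ethan-1-one | CC(=O)c1c(OCOC)cc(OCOC)c(C[C@@H](CC=C(C)C)[C@@H](C)CO[Si](C)(C)C(C)(C)C)c1F | intermediate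
18 | 4-hydroxy-2-methoxybenzaldehyde | COc1cc(O)ccc1C=O | starting material
19 | 2-methoxy-4-(methoxymethoxy)benzaldehyde | COCOc1ccc(C=O)c(OC)c1 | intermediate
20 | (E)-chalcone from 17 and 19 | COCOc1ccc(/C=C/C(=O)c2c(OCOC)cc(OCOC)c(C[C@@H](CC=C(C)C)[C@@H](C)CO[Si](C)(C)C(C)(C)C)c2F)c(OC)c1 | intermediate
21 | (3S)-β-(pinacolboryl) ketone from 20 | COCOc1ccc([C@H](CC(=O)c2c(OCOC)cc(OCOC)c(C[C@@H](CC=C(C)C)[C@@H](C)CO[Si](C)(C)C(C)(C)C)c2F)B2OC(C)(C)C(C)(C)O2)c(OC)c1 | intermediate
22 | (3S)-β-hydroxy ketone (open-chain precursor of ring C) | COCOc1ccc([C@@H](O)CC(=O)c2c(OCOC)cc(OCOC)c(C[C@@H](CC=C(C)C)[C@@H](C)CO[Si](C)(C)C(C)(C)C)c2F)c(OC)c1 | intermediate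
23 | potassium alkoxide of 22 | COCOc1ccc([C@@H]([O-])CC(=O)c2c(OCOC)cc(OCOC)c(C[C@@H](CC=C(C)C)[C@@H](C)CO[Si](C)(C)C(C)(C)C)c2F)c(OC)c1.[K+] | intermediate
24 | (2S)-8-[(2R,3R)-4-[(tert-butyldimethylsilyl)oxy]-3-methyl-2-(3-methylbut-2-en-1-yl)butyl]-2-[2-methoxy-4-(methoxymethoxy)phenyl]-5,7-bis(methoxymethoxy)chroman-4-one | COCOc1ccc([C@@H]2CC(=O)c3c(OCOC)cc(OCOC)c(C[C@@H](CC=C(C)C)[C@@H](C)CO[Si](C)(C)C(C)(C)C)c3O2)c(OC)c1 | intermediate
25 | (2S)-5,7-dihydroxy-8-[(2R,3R)-4-hydroxy-3-methyl-2-(3-methylbut-2-en-1-yl)butyl]-2-(4-hydroxy-2-methoxyphenyl)chroman-4-one (CNP0081318.1) | COc1cc(O)ccc1[C@@H]1CC(=O)c2c(O)cc(O)c(C[C@@H](CC=C(C)C)[C@@H](C)CO)c2O1 | target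

Total step count: 14. Longest linear sequence: 10 steps (steps 4–9 and 11–14, from 6).

Steps most likely to fail

Step 13. Retro-aldol cleavage or E1cB dehydration of the aldolate may compete with substitution at the hindered, electron-rich fluoroarene, and base-induced ring opening of the product would erode C2. The fallback sets out from 22 and comes back at 24 at another oxidation level. Evans–Saksena reduction of 22 with Me4NBH(OAc)3 (MeCN/AcOH, −20 °C) should give the anti-1,3-diol F1, in which neither retro-aldol nor E1cB is possible. Treatment with KOt-Bu in DMSO/THF at 60–80 °C should close the same O1–C8a bond by SNAr, since only the C2 alkoxide can reach C8a in a six-membered ring, to give the flavan-4-ol F2. Oxidation of the benzylic alcohol with Dess–Martin periodinane returns to 24.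

Step 12. Facial discrimination at C-β may be poor on this chalcone, whose aryl ketone is twisted and whose β-aryl group is electron-rich and ortho-substituted; the boronate may also protodeboronate before oxidation. The fallback sets out from 20 and comes back at 22. Juliá–Colonna epoxidation (poly-D-leucine, urea–H2O2, DBU, THF) should give the (2S,3R)-epoxy ketone F3, the alkene of the side chain being inert to the nucleophilic oxidant. Reductive opening of the C-α–O bond with SmI2 (THF/MeOH, −90 °C) then delivers 22 with the C-β oxygen retained.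

Step 9. Oxidative addition and transmetalation may be slow at the doubly ortho-substituted iodide, so that protodezincation or β-hydride elimination of the β-branched alkylzinc takes over. The fallback reverses the polarity; it sets out from 14 and 3 and comes back at 17. Alcohol 14 is converted with Tf2O and 2,6-lutidine (CH2Cl2, −78 °C) into the triflate F4. Arylmagnesium chloride 4, made from 3 as in step 3, is alkylated with F4 under CuBr·SMe2 catalysis (THF, −30 °C) to give the aryl iodide F5. A second iodine–magnesium exchange (iPrMgCl·LiCl) and acylation with N-methoxy-N-methylacetamide return to 17.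

Further compounds
F1 | step 13 | (1S,3S)-1-{3-[(2R,3R)-4-[(tert-butyldimethylsilyl)oxy]-3-methyl-2-(3-methylbut-2-en-1-yl)butyl]-2-fluoro-4,6-bis(methoxymethoxy)phenyl}-3-[2-methoxy-4-(methoxymethoxy)phenyl]propane-1,3-diol | COCOc1ccc([C@@H](O)C[C@H](O)c2c(OCOC)cc(OCOC)c(C[C@@H](CC=C(C)C)[C@@H](C)CO[Si](C)(C)C(C)(C)C)c2F)c(OC)c1
F2 | step 13 | (2S,4S)-8-[(2R,3R)-4-[(tert-butyldimethylsilyl)oxy]-3-methyl-2-(3-methylbut-2-en-1-yl)butyl]-2-[2-methoxy-4-(methoxymethoxy)phenyl]-5,7-bis(methoxymethoxy)chroman-4-ol | COCOc1ccc([C@@H]2C[C@H](O)c3c(OCOC)cc(OCOC)c(C[C@@H](CC=C(C)C)[C@@H](C)CO[Si](C)(C)C(C)(C)C)c3O2)c(OC)c1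
F3 | step 12 | {3-[(2R,3R)-4-[(tert-butyldimethylsilyl)oxy]-3-methyl-2-(3-methylbut-2-en-1-yl)butyl]-2-fluoro-4,6-bis(methoxymethoxy)phenyl}{(2S,3R)-3-[2-methoxy-4-(methoxymethoxy)phenyl]oxiran-2-yl}methanone | O=C(c1c(OCOC)cc(OCOC)c(C[C@@H](CC=C(C)C)[C@@H](C)CO[Si](C)(C)C(C)(C)C)c1F)[C@H]1O[C@@H]1c1ccc(OCOC)cc1OC
F4 | step 9 | (2S,3R)-4-[(tert-butyldimethylsilyl)oxy]-3-methyl-2-(3-methylbut-2-en-1-yl)butyl trifluoromethanesulfonate | C[C@@H](CO[Si](C)(C)C(C)(C)C)[C@H](CC=C(C)C)COS(=O)(=O)C(F)(F)F
F5 | step 9 | tert-butyl{[(2R,3R)-3-[2-fluoro-3-iodo-4,6-bis(methoxymethoxy)benzyl]-2,6-dimethylhept-5-en-1-yl]oxy}dimethylsilane | COCOc1cc(OCOC)c(C[C@@H](CC=C(C)C)[C@@H](C)CO[Si](C)(C)C(C)(C)C)c(F)c1I
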